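**Retrosynthetic overview**

1. The target is reached by opening a cis 6β,12-lactone with hydroxide; the C8 ester comes from Yamaguchi acylation of an 8β-alcohol with the acid made from the Roche ester.
2. The 8β-OH comes from α-face hydride reduction of a C8 ketone, the lactone from MnO2 oxidation of a 6β,12-diol, and the 6β-OH from LiBH(s-Bu)3 reduction of the C6 ketone.
3. The C8 ketone (masked as its oxime) comes from a photochemical 1,5-hydrogen-shift relay that starts at the C12 alkoxy radical (the new step).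
4. The vinyl group on C10 and the propenyl group on C5 come from a [2+2] photocycloaddition of a β-methyl enone with a 1-substituted cyclobutene (key C–C bonds, quaternary C10), followed by thermal cycloreversion.
5. Rings: the cyclohexane is bought as (1S,4R)-p-mentha-2,8-dien-1-ol, which also supplies C7; two cyclobutanes are made in the photoaddition and opened again; the lactone is closed late and opened in the last step.

Notation and assumption: elemane numbering is used (C10 bears CH3-14 and the vinyl group C1=C2, C5 bears C4(=C3H2)C15, C7 bears C11(=C13H2)C12; β is the face of CH3-14), and the target is taken as the free γ-hydroxy acid, isolated cold at pH 5 because acid closes it to the 6,12-lactone.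

**Step 1**
Reactants: 1 (1S,4R)-p-mentha-2,8-dien-1-ol [(1S,4R)-1-methyl-4-(prop-1-en-2-yl)cyclohex-2-en-1-ol]
Product: 2 (6S)-3-methyl-6-(prop-1-en-2-yl)cyclohex-2-en-1-one [(S)-isopiperitenone]
Conditions: IBX (1.5 equiv), DMSO, 45 °C
Reagents that add atoms: none
Why: Babler–Dauben-type oxidative 1,3-transposition of the tertiary allylic alcohol moves its oxygen to C3 and oxidises it to the enone carbonyl, which erases the carbinol centre and leaves the isopropenyl-bearing stereocentre (future C7) untouched under non-basic conditions.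

**Step 2**
Reactants: 2 (6S)-3-methyl-6-(prop-1-en-2-yl)cyclohex-2-en-1-one
Product: 3 (6S)-6-(3-hydroxyprop-1-en-2-yl)-3-methylcyclohex-2-en-1-one
Conditions: SeO2 (0.3 equiv), t-BuOOH (3 equiv), CH2Cl2, 0 °C to rt
Reagents that add atoms: tert-butyl hydroperoxide CC(C)(C)OO (its oxygen is relayed through SeO2, O=[Se]=O)
Why: SeO2-catalysed allylic hydroxylation (ene reaction then [2,3]-shift) attacks only the electron-rich 1,1-disubstituted alkene and prefers its methyl group, the neutral medium keeps the enolisable C6 stereocentre, and no new stereocentre is formed.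

**Step 3**
Reactants: 4 cyclobut-1-en-1-ylmethanol
Product: 5 tert-butyl(cyclobut-1-en-1-ylmethoxy)dimethylsilane
Conditions: TBSCl, imidazole, CH2Cl2, 0 °C to rt
Reagents that add atoms: tert-butyldimethylsilyl chloride CC(C)(C)[Si](C)(C)Cl
Why: standard silylation of a primary alcohol, so that later only the C12 hydroxyl is free.

**Step 4**
Reactants: 3 (6S)-6-(3-hydroxyprop-1-en-2-yl)-3-methylcyclohex-2-en-1-one; 5 tert-butyl(cyclobut-1-en-1-ylmethoxy)dimethylsilane
Product: 6 (8S)-5-[(tert-butyldimethylsilyloxy)methyl]-8-(3-hydroxyprop-1-en-2-yl)-1-methyltricyclo[4.4.0.0(2,5)]decan-7-one (cis-anti-cis; cyclobutane carbons C2 and C5 on the face of the six-membered ring opposite the C8 side chain)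
Conditions: hν (365 nm, Pyrex), 5 (5 equiv), CH2Cl2, −40 °C
Reagents that add atoms: none
Why: enone–alkene [2+2] photocycloaddition through the enone triplet joins the β-carbon to the unsubstituted and the α-carbon to the substituted cyclobutene carbon (head-to-head, avoiding two adjacent quaternary carbons) on the face anti to the C6 side chain, which sets the methyl-bearing quaternary carbon under control of the bought stereocentre, the minor facial isomer being removed by chromatography; the same reaction type is known for piperitone and 1-methylcyclobutene.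

**Step 5**
Reactants: 6 the tricyclic photoadduct
Product: 8 (5αH,7αH)-12-hydroxy-15-(tert-butyldimethylsilyloxy)elema-1,3,11(13)-trien-6-one, via C5-epimeric ketone 7 (not isolated)
Conditions: PhMe, 200 °C (sealed tube); then DBU (0.2 equiv), rt
Reagents that add atoms: none
Why: thermal cycloreversion of the bicyclo[2.2.0]hexane unit (photo-thermal metathesis) unveils the vinyl and the 2-propenyl group cis to each other in 7, and DBU then epimerises C5 (α to the ketone) to the thermodynamic isomer in which all three alkenyl groups are equatorial and CH3-14 is axial, with C10 and C7 unchanged.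

**Step 6**
Reactants: 8 (5αH,7αH)-12-hydroxy-15-(tert-butyldimethylsilyloxy)elema-1,3,11(13)-trien-6-one
Product: 10 (5αH,7αH)-12-hydroxy-8-(hydroxyimino)-15-(tert-butyldimethylsilyloxy)elema-1,3,11(13)-trien-6-one, via C8-nitroso ketone 9 (not isolated)
Conditions: (n-Bu4N)2CeCl6 (5 mol%), t-BuONO (2 equiv), MeCN, 400 nm LEDs, 20 °C; then i-PrOH, 60 °C
Reagents that add atoms: tert-butyl nitrite CC(C)(C)ON=O
Why: Proposed new method: LMCT excitation of the tetravalent cerium alkoxide of the free C12–OH releases the C12 alkoxy radical, a six-membered 1,5-hydrogen shift (the only δ-hydrogens are on C8 because C6 is a carbonyl carbon) gives the C8 radical, which is trapped at nitrogen by tert-butyl nitrite to form the C8–N bond of nitroso compound 9 while the expelled tert-butoxyl radical reoxidises trivalent cerium, and 9 tautomerises to oxime 10, so C8 reaches the ketone oxidation level in masked form without creating a stereocentre; the closest known reactions are the Barton nitrite photolysis, the cerium-LMCT δ-amination of alkanols with azodicarboxylates and the nitrosation of alkyl radicals by alkyl nitrites.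

**Step 7**
Reactants: 10 the C8 oxime ketone
Product: 11 (5αH,7αH)-6β,12-dihydroxy-8-(hydroxyimino)-15-(tert-butyldimethylsilyloxy)elema-1,3,11(13)-triene
Conditions: LiBH(s-Bu)3 (4 equiv), THF, −78 °C; then H2O
Reagents that add atoms: none
Why: the bulky hydride attacks the C6 ketone from the equatorial α-side, away from the syn-axial CH3-14, so the axial 6β-alcohol is formed (steric approach control in a ketone reduction), and the oxime is not reduced at this temperature.

**Step 8**
Reactants: 11 the 6β,12-diol oxime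
Product: 14 (5αH,7αH)-8-oxo-15-(tert-butyldimethylsilyloxy)elema-1,3,11(13)-trien-6β,12-olide, via lactol oxime 12 (not isolated), via oxime lactone 13 (not isolated)
Conditions: MnO2 (25 equiv), CH2Cl2, rt; then glyoxylic acid monohydrate (5 equiv), THF/H2O, rt
Reagents that add atoms: water O
Why: MnO2 oxidises only the allylic alcohol to the enal, which closes with the cis 6β-OH to lactol 12 and is oxidised on to the α-methylene lactone 13 (oxidative lactonisation), after which trans-oximation to glyoxylic acid frees the C8 ketone under mild acid, with no stereocentre changed.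

**Step 9**
Reactants: 14 the 8-oxo lactone
Product: 15 (5αH,7αH)-8β-hydroxy-15-(tert-butyldimethylsilyloxy)elema-1,3,11(13)-trien-6β,12-olide
Conditions: NaBH4 (1.5 equiv), CeCl3·7H2O (1.5 equiv), MeOH, −78 °C
Reagents that add atoms: none
Why: Luche reduction is 1,2-selective and spares the methylene lactone, and hydride arrives from the α-face because the β-face of C8 is blocked by the syn-axial CH3-14 and the axial lactone oxygen on C6, which gives the axial 8β-alcohol.

**Step 10**
Reactants: 16 methyl (R)-3-hydroxy-2-methylpropanoate (Roche ester)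
Product: 17 methyl (R)-3-(tert-butyldimethylsilyloxy)-2-methylpropanoate
Conditions: TBSCl, imidazole, DMF, rt
Reagents that add atoms: tert-butyldimethylsilyl chloride CC(C)(C)[Si](C)(C)Cl
Why: standard silylation of the primary alcohol, which does not touch the bought stereocentre.

**Step 11**
Reactants: 17 methyl (R)-3-(tert-butyldimethylsilyloxy)-2-methylpropanoate
Product: 18 (R)-3-(tert-butyldimethylsilyloxy)-2-methylpropanoic acid
Conditions: LiOH·H2O (2 equiv), THF/MeOH/H2O, 0 °C to rt; then 1 M HCl to pH 4, 0 °C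
Reagents that add atoms: lithium hydroxide [Li+].[OH-]
Why: ester saponification under mild conditions that do not epimerise the α-stereocentre or cleave the silyl ether.

**Step 12**
Reactants: 15 the 8β-hydroxy lactone; 18 (R)-3-(tert-butyldimethylsilyloxy)-2-methylpropanoic acid
Product: 20 (5αH,7αH)-8β-[(R)-3-(tert-butyldimethylsilyloxy)-2-methylpropanoyloxy]-15-(tert-butyldimethylsilyloxy)elema-1,3,11(13)-trien-6β,12-olide, via mixed anhydride 19 (not isolated)
Conditions: 18, 2,4,6-trichlorobenzoyl chloride, Et3N, THF, rt; then 15, DMAP, PhMe, 40 °C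
Reagents that add atoms: none
Why: Yamaguchi esterification through mixed anhydride 19 acylates the hindered axial 8β-OH on oxygen, so C8 and the side-chain centre keep their configuration.

**Step 13**
Reactants: 20 the bis-silyl ester lactone
Product: 21 (5αH,7αH)-15-hydroxy-8β-[(R)-3-hydroxy-2-methylpropanoyloxy]elema-1,3,11(13)-trien-6β,12-olide
Conditions: HF·pyridine, pyridine/THF, 0 °C to rt
Reagents that add atoms: none
Why: fluoride-mediated desilylation removes both primary TBS ethers and leaves the lactone and the ester untouched.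

**Step 14**
Reactants: 21 the diol ester lactone
Product: 22 (5αH,7αH)-6β,15-dihydroxy-8β-[(R)-3-hydroxy-2-methylpropanoyloxy]elema-1,3,11(13)-trien-12-oic acid (CNP0462645.2)
Conditions: LiOH (1.2 equiv), THF/H2O 3:1, 0 °C; then 0.1 M HCl to pH 5, 0 °C, EtOAc
Reagents that add atoms: lithium hydroxide [Li+].[OH-]
Why: chemoselective saponification, because the strained α-methylene γ-lactone is opened much faster than the hindered, α-branched secondary ester, and cold acidification to pH 5 gives the free hydroxy acid without touching a stereocentre.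

**Compound list**

1 | (1S,4R)-p-mentha-2,8-dien-1-ol | C[C@@]1(O)C=C[C@H](C(C)=C)CC1 | starting material
2 | (6S)-3-methyl-6-(prop-1-en-2-yl)cyclohex-2-en-1-one | CC1=CC(=O)[C@H](C(C)=C)CC1 | intermediate
3 | (6S)-6-(3-hydroxyprop-1-en-2-yl)-3-methylcyclohex-2-en-1-one | CC1=CC(=O)[C@H](C(=C)CO)CC1 | intermediate
4 | cyclobut-1-en-1-ylmethanol | OCC1=CCC1 | starting material
5 | tert-butyl(cyclobut-1-en-1-ylmethoxy)dimethylsilane | CC(C)(C)[Si](C)(C)OCC1=CCC1 | intermediate
6 | (8S)-5-[(tert-butyldimethylsilyloxy)methyl]-8-(3-hydroxyprop-1-en-2-yl)-1-methyltricyclo[4.4.0.0(2,5)]decan-7-one, cis-anti-cis, cyclobutanes anti to the C8 side chain | C[C@@]12CC[C@@H](C(=C)CO)C(=O)[C@@H]1[C@@]1(CO[Si](C)(C)C(C)(C)C)CC[C@H]12 | intermediate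
7 | (5βH,7αH)-12-hydroxy-15-(tert-butyldimethylsilyloxy)elema-1,3,11(13)-trien-6-one (C5 epimer of 8, not isolated) | C=C[C@]1(C)CC[C@@H](C(=C)CO)C(=O)[C@@H]1C(=C)CO[Si](C)(C)C(C)(C)C | intermediate
8 | (5αH,7αH)-12-hydroxy-15-(tert-butyldimethylsilyloxy)elema-1,3,11(13)-trien-6-one | C=C[C@]1(C)CC[C@@H](C(=C)CO)C(=O)[C@H]1C(=C)CO[Si](C)(C)C(C)(C)C | intermediate
9 | (5αH,7αH)-12-hydroxy-8-nitroso-15-(tert-butyldimethylsilyloxy)elema-1,3,11(13)-trien-6-one (C8 epimer mixture, not isolated) | C=C[C@]1(C)CC(N=O)[C@@H](C(=C)CO)C(=O)[C@H]1C(=C)CO[Si](C)(C)C(C)(C)C | intermediate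
10 | (5αH,7αH)-12-hydroxy-8-(hydroxyimino)-15-(tert-butyldimethylsilyloxy)elema-1,3,11(13)-trien-6-one (E/Z mixture) | C=C[C@]1(C)CC(=NO)[C@@H](C(=C)CO)C(=O)[C@H]1C(=C)CO[Si](C)(C)C(C)(C)C | intermediate
11 | (5αH,7αH)-6β,12-dihydroxy-8-(hydroxyimino)-15-(tert-butyldimethylsilyloxy)elema-1,3,11(13)-triene | C=C[C@]1(C)CC(=NO)[C@@H](C(=C)CO)[C@@H](O)[C@H]1C(=C)CO[Si](C)(C)C(C)(C)C | intermediate
12 | 6β,12-lactol of the C12 aldehyde, 8-oxime (anomer mixture, not isolated) | C=C[C@]1(C)CC(=NO)[C@H]2C(=C)C(O)O[C@H]2[C@H]1C(=C)CO[Si](C)(C)C(C)(C)C | intermediate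
13 | (5αH,7αH)-8-(hydroxyimino)-15-(tert-butyldimethylsilyloxy)elema-1,3,11(13)-trien-6β,12-olide (not isolated) | C=C[C@]1(C)CC(=NO)[C@H]2C(=C)C(=O)O[C@H]2[C@H]1C(=C)CO[Si](C)(C)C(C)(C)C | intermediate
14 | (5αH,7αH)-8-oxo-15-(tert-butyldimethylsilyloxy)elema-1,3,11(13)-trien-6β,12-olide | C=C[C@]1(C)CC(=O)[C@H]2C(=C)C(=O)O[C@H]2[C@H]1C(=C)CO[Si](C)(C)C(C)(C)C | intermediate
15 | (5αH,7αH)-8β-hydroxy-15-(tert-butyldimethylsilyloxy)elema-1,3,11(13)-trien-6β,12-olide | C=C[C@]1(C)C[C@@H](O)[C@H]2C(=C)C(=O)O[C@H]2[C@H]1C(=C)CO[Si](C)(C)C(C)(C)C | intermediate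
16 | methyl (R)-3-hydroxy-2-methylpropanoate | COC(=O)[C@H](C)CO | starting material
17 | methyl (R)-3-(tert-butyldimethylsilyloxy)-2-methylpropanoate | COC(=O)[C@H](C)CO[Si](C)(C)C(C)(C)C | intermediate
18 | (R)-3-(tert-butyldimethylsilyloxy)-2-methylpropanoic acid | OC(=O)[C@H](C)CO[Si](C)(C)C(C)(C)C | intermediate
19 | (R)-3-(tert-butyldimethylsilyloxy)-2-methylpropanoic 2,4,6-trichlorobenzoic anhydride (not isolated) | O=C(OC(=O)c1c(Cl)cc(Cl)cc1Cl)[C@H](C)CO[Si](C)(C)C(C)(C)C | intermediate
20 | (5αH,7αH)-8β-[(R)-3-(tert-butyldimethylsilyloxy)-2-methylpropanoyloxy]-15-(tert-butyldimethylsilyloxy)elema-1,3,11(13)-trien-6β,12-olide | C=C[C@]1(C)C[C@@H](OC(=O)[C@H](C)CO[Si](C)(C)C(C)(C)C)[C@H]2C(=C)C(=O)O[C@H]2[C@H]1C(=C)CO[Si](C)(C)C(C)(C)C | intermediate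
21 | (5αH,7αH)-15-hydroxy-8β-[(R)-3-hydroxy-2-methylpropanoyloxy]elema-1,3,11(13)-trien-6β,12-olide | C=C[C@]1(C)C[C@@H](OC(=O)[C@H](C)CO)[C@H]2C(=C)C(=O)O[C@H]2[C@H]1C(=C)CO | intermediate
22 | (5αH,7αH)-6β,15-dihydroxy-8β-[(R)-3-hydroxy-2-methylpropanoyloxy]elema-1,3,11(13)-trien-12-oic acid | C=C[C@]1(C)C[C@@H](OC(=O)[C@H](C)CO)[C@@H](C(=C)C(=O)O)[C@@H](O)[C@H]1C(=C)CO | target

**Step count and risks**

Total step count: 14 (steps 3, 10 and 11 are side branches). Longest linear sequence: 11 steps (1, 2, 4, 5, 6, 7, 8, 9, 12, 13, 14).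

The three steps most likely to fail:

Step 6 (the proposed new relay oximation). The catalytic cycle is untested, the alkoxy radical is allylic, and the tert-butoxyl radical may abstract hydrogen unselectively before trivalent cerium quenches it. The fallback uses known chemistry, sets out from 8 and comes back at 14. TMSOTf/Et3N gives the bis-silyl dienol ether 6,12-bis(trimethylsilyloxy)-15-(tert-butyldimethylsilyloxy)elema-1,3,6,11(13)-tetraene F4 (the enol ether can only be dehydrogenated toward C8 because C10 is quaternary). Pd(OAc)2 in MeCN (Saegusa–Ito) and citric-acid work-up give the enone 12-hydroxy-15-(tert-butyldimethylsilyloxy)elema-1,3,7,11(13)-tetraen-6-one F5. CuCl/NaOt-Bu/B2pin2/MeOH adds boron to C8 anti to CH3-14 with protonation at C7 to give the 8α-pinacolboronate F6, and NaBO3·4H2O gives the 8α-hydroxy ketone F7. LiBH(s-Bu)3 reduces C6 to the 6β,8α,12-triol F8, MnO2 closes the 8α-hydroxy-6β,12-olide F9, and Dess–Martin periodinane oxidises its 8α-alcohol to 14.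

Step 4 (photocycloaddition). The risks are regiochemistry with the trisubstituted cyclobutene, facial selectivity, and competing intramolecular photoreactions of the β,γ-unsaturated enone. The fallback sets out from 3 and comes back at 7. Irradiation (365 nm) with commercial tert-butyldimethyl(prop-2-yn-1-yloxy)silane gives the cyclobutene photoadduct 8-[(tert-butyldimethylsilyloxy)methyl]-3-(3-hydroxyprop-1-en-2-yl)-6-methylbicyclo[4.2.0]oct-7-en-2-one F3 (cis-fused, cyclobutene anti to the C3 side chain). Ring-opening metathesis with ethylene (1 atm) and second-generation Grubbs catalyst RuCl2(=CHPh)(PCy3)(H2IMes) in CH2Cl2 at rt converts F3 into 7 without heating, and the DBU treatment of step 5 then gives 8.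

Step 2 (allylic hydroxylation). SeO2 may over-oxidise to the enal or attack the ring methine next to the carbonyl. The fallback sets out from 2 and comes back at 3. Ene-type chlorination with NaOCl/CeCl3·7H2O in CH2Cl2/H2O at 0 °C gives the allylic chloride (6S)-6-(3-chloroprop-1-en-2-yl)-3-methylcyclohex-2-en-1-one F1. HCO2Na with catalytic n-Bu4NI in DMF gives the formate 2-[(1S)-4-methyl-2-oxocyclohex-3-en-1-yl]prop-2-en-1-yl formate F2, and NaHCO3 in MeOH at 0 °C releases 3.

**Further compounds**

F1 | step 2 | (6S)-6-(3-chloroprop-1-en-2-yl)-3-methylcyclohex-2-en-1-one | CC1=CC(=O)[C@H](C(=C)CCl)CC1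
F2 | step 2 | 2-[(1S)-4-methyl-2-oxocyclohex-3-en-1-yl]prop-2-en-1-yl formate | CC1=CC(=O)[C@H](C(=C)COC=O)CC1
F3 | step 4 | 8-[(tert-butyldimethylsilyloxy)methyl]-3-(3-hydroxyprop-1-en-2-yl)-6-methylbicyclo[4.2.0]oct-7-en-2-one, cis-fused, cyclobutene anti to the C3 side chain | C[C@@]12CC[C@@H](C(=C)CO)C(=O)[C@@H]1C(CO[Si](C)(C)C(C)(C)C)=C2
F4 | step 6 | (5αH)-6,12-bis(trimethylsilyloxy)-15-(tert-butyldimethylsilyloxy)elema-1,3,6,11(13)-tetraene | C=C[C@]1(C)CCC(C(=C)CO[Si](C)(C)C)=C(O[Si](C)(C)C)[C@H]1C(=C)CO[Si](C)(C)C(C)(C)C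
F5 | step 6 | (5αH)-12-hydroxy-15-(tert-butyldimethylsilyloxy)elema-1,3,7,11(13)-tetraen-6-one | C=C[C@]1(C)CC=C(C(=C)CO)C(=O)[C@H]1C(=C)CO[Si](C)(C)C(C)(C)C
F6 | step 6 | (5αH,7αH)-12-hydroxy-8α-(4,4,5,5-tetramethyl-1,3,2-dioxaborolan-2-yl)-15-(tert-butyldimethylsilyloxy)elema-1,3,11(13)-trien-6-one | C=C[C@]1(C)C[C@H](B2OC(C)(C)C(C)(C)O2)[C@@H](C(=C)CO)C(=O)[C@H]1C(=C)CO[Si](C)(C)C(C)(C)C
F7 | step 6 | (5αH,7αH)-8α,12-dihydroxy-15-(tert-butyldimethylsilyloxy)elema-1,3,11(13)-trien-6-one | C=C[C@]1(C)C[C@H](O)[C@@H](C(=C)CO)C(=O)[C@H]1C(=C)CO[Si](C)(C)C(C)(C)C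
F8 | step 6 | (5αH,7αH)-15-(tert-butyldimethylsilyloxy)elema-1,3,11(13)-triene-6β,8α,12-triol | C=C[C@]1(C)C[C@H](O)[C@@H](C(=C)CO)[C@@H](O)[C@H]1C(=C)CO[Si](C)(C)C(C)(C)C
F9 | step 6 | (5αH,7αH)-8α-hydroxy-15-(tert-butyldimethylsilyloxy)elema-1,3,11(13)-trien-6β,12-olide | C=C[C@]1(C)C[C@H](O)[C@H]2C(=C)C(=O)O[C@H]2[C@H]1C(=C)CO[Si](C)(C)C(C)(C)C
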